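**Retrosynthetic overview** (guaiane numbering: C1/C5 ring fusion, C4 carbinol, C6–C9, C10 bearing C14, C11 isopropyl CH, C15 on C4)
1. Endgame: 8-O-angeloylation; the anti 6-OAc/8-OH pair from an Evans–Tishchenko reduction of a 6-hydroxy-8-ketone; that ketol from SmI2 excision of the C9–O bond of a 6,9-oxygen-bridged 8-ketone (temporary 8-oxabicyclo[3.2.1]octane ring).
2. The C4 carbinol comes from radical hydration of a C4 exocyclic methylene; the C14 methyl from the ester that serves as acceptor group of the carbenoid.
3. Key disconnection C9–C10 and C5–C6: a (4+3) cycloaddition (cyclopropanation, then divinylcyclopropane rearrangement) of the rhodium vinylcarbenoid C10–C1=C5 from a cyclopentenyl diazoacetate with 3-siloxy-4-isopropylfuran (C6–C7–C8–C9 plus the bridge oxygen).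
4. Enabling feature: in the seven-membered ring the C1=C10 ring-fusion alkene lies 1,4 to C7–C8 (a masked cyclohepta-1,4-diene), C8 carries oxygen, and O6 is cis to H5, so O6 can be the furan oxygen.
5. Ring order: five-membered ring (from cyclopentane-1,3-dione) and furan first; seven-membered ring and oxygen bridge together in the key step; bridge opened again in step 12.

Key step: step 6

Assumption: the Rh2(PTAD)4 enantiomer is taken to be the one that gives the (4+3) adduct of step 6 with the configuration drawn. The (S)-lactate auxiliary in the fallback to step 6 is taken to give the same configuration. If its sense of induction is the opposite, the (R)-lactate is used and nothing else changes.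

**Step 1**
Reactants: 1 cyclopentane-1,3-dione
Product: 2 3-iodocyclopent-2-en-1-one
Conditions: PPh3, I2, Et3N, MeCN, rt then reflux
Reagents that add atoms: iodine, II
Why: Appel-type deoxyiodination of the enol of the 1,3-diketone (iodophosphonium activation, then addition–elimination by iodide) is the standard entry to 3-iodoenones.

**Step 2**
Reactants: 2 3-iodocyclopent-2-en-1-one; 3 ethyl diazoacetate
Product: 4 ethyl 2-diazo-2-(3-oxocyclopent-1-en-1-yl)acetate
Conditions: Pd(PPh3)4 (5 mol %), nBu4NBr, Et3N, MeCN, rt
Reagents that add atoms: none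
Why: Palladium-catalyzed C–H vinylation of an acceptor diazo compound (oxidative addition of zerovalent palladium into the C–I bond, deprotonative palladation of the diazoacetate, reductive elimination) should give the vinyldiazoacetate with the diazo group intact.

**Step 3**
Reactants: 5 3-methylbutanal; 6 morpholine
Product: 7 (E)-4-(3-methylbut-1-en-1-yl)morpholine
Conditions: K2CO3, Et2O, 0 °C → rt
Reagents that add atoms: none
Why: Enamine condensation of an aldehyde with a secondary amine, which should give the E enamine.

**Step 4**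
Reactants: 7 (E)-4-(3-methylbut-1-en-1-yl)morpholine; 8 chloroacetyl chloride
Product: 10 2-(chloroacetyl)-3-methylbutanal, via enaminone 9 (not isolated)
Conditions: Et3N, Et2O, 0 °C → rt; then 1 M HCl, rt
Reagents that add atoms: water, O
Why: Stork enamine C-acylation followed by hydrolysis of the vinylogous amide should give the 2-acyl aldehyde, mainly as its chelated hydroxymethylene enol.

**Step 5**
Reactants: 10 2-(chloroacetyl)-3-methylbutanal
Product: 12 tert-butyl[(4-isopropylfuran-3-yl)oxy]dimethylsilane, via 4-isopropylfuran-3(2H)-one 11 (not isolated)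
Conditions: Et3N, CH2Cl2, 0 °C → rt; then TBSOTf, 0 °C
Reagents that add atoms: tert-butyldimethylsilyl triflate, CC(C)(C)[Si](C)(C)OS(=O)(=O)C(F)(F)F
Why: The Z enolate of the β-ketoaldehyde should close by 5-exo-tet O-alkylation onto the chloromethyl ketone, and O-silylation of the C2 enolate of the furanone then gives the aromatic 3-siloxyfuran (silyl enol ether formation).

**Step 6**
Reactants: 4 ethyl 2-diazo-2-(3-oxocyclopent-1-en-1-yl)acetate; 12 tert-butyl[(4-isopropylfuran-3-yl)oxy]dimethylsilane
Product: 14 ethyl (5R,6S,9R)-8-(tert-butyldimethylsilyloxy)-6,9-epoxy-4-oxo-15-norguaia-1(10),7-dien-14-oate, via endo-divinylcyclopropane 13 (not isolated)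
Conditions: Rh2(PTAD)4 (1 mol %, with the enantiomer chosen to give 14 as drawn), toluene/hexanes, −20 °C → rt, slow addition of 4 to 12 (2 equiv)
Reagents that add atoms: none
Why: Loss of N2 from 4 gives the rhodium vinylcarbenoid, whose carbene carbon (C10) attacks C2 of furan 12 (the future C9, both α to the ring oxygen and β-carbon of the silyl enol ether) and closes to the endo cis-divinylcyclopropane 13, whose [3,3] (Cope) rearrangement through the boat transition state then forms C5–C6. The closest known reaction type is the tandem cyclopropanation/divinylcyclopropane rearrangement of vinyldiazoacetates with furans to 8-oxabicyclo[3.2.1]octadienes. The cyclopropane closes by (2+1) carbene addition to the C2=C3 bond of the furan, and the seven-membered carbocycle (with it the oxane ring of the oxygen-bridged bicycle) closes by the [3,3] shift that opens the cyclopropane again, a net (4+3) cycloaddition. C9 is set by the chiral dirhodium carboxylate, which selects the enantioface of the furan; C6 is tied to C9 by the bridging oxygen; C5 follows from the boat transition state, in which 5-H points inwards and ends cis to the bridge while C4 ends outside. The step needs site selectivity for the C2=C3 bond (secured by the OTBS donor and by the isopropyl group shielding C5 of the furan), endo placement of the cyclopentenyl group (the usual preference of donor/acceptor carbenoids) and ring closure ahead of proton loss or silyl transfer from the zwitterion-like adduct (non-polar solvent, low temperature). The ring locks the C4 carbonyl trans to the carbene carbon, so furan formation from the carbenoid itself is excluded.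

**Step 7**
Reactants: 14 (4+3) adduct
Product: 15 ethyl 8-(tert-butyldimethylsilyloxy)-6,9-epoxyguaia-1(10),4(15),7-trien-14-oate
Conditions: Cp2TiMe2 (2 equiv), toluene, 65 °C, dark
Reagents that add atoms: dimethyltitanocene Cp2TiMe2, C[Ti](C)(C1C=CC=C1)C1C=CC=C1
Why: Petasis methylenation (titanium methylidene, oxatitanacyclobutane) is non-basic, so the acidic C5–H between ketone and enoate should survive, and the ketone reacts ahead of the hindered conjugated ester.

**Step 8**
Reactants: 15 trienoate
Product: 16 8-(tert-butyldimethylsilyloxy)-6,9-epoxyguaia-1(10),4(15),7-trien-14-ol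
Conditions: iBu2AlH (2.5 equiv), CH2Cl2, −78 → 0 °C; aq. potassium sodium tartrate
Reagents that add atoms: none
Why: 1,2-Reduction of the enoate by the aluminium hydride should give the allylic alcohol, the silyl enol ether and the alkenes being inert.

**Step 9**
Reactants: 16 allylic alcohol
Product: 18 8-(tert-butyldimethylsilyloxy)-6,9-epoxyguaia-1(10),4(15),7-triene, via allylic mesylate 17 (not isolated)
Conditions: MsCl, Et3N, THF, −40 °C; then LiBHEt3, −40 → 0 °C
Reagents that add atoms: none
Why: Mesylation and SN2 hydride displacement at the primary allylic carbon should give the C14 methyl group, SN2′ attack at the fully substituted C1 being disfavoured so that the C1=C10 alkene stays in place.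

**Step 10**
Reactants: 18 silyl enol ether
Product: 20 6,9-epoxyguaia-1(10),4(15)-dien-8-one (isopropyl cis to the oxygen bridge), via C7-epimeric ketone 19 (not isolated)
Conditions: 1 M HCl, THF, 0 °C → rt; then DBU (0.2 equiv), CH2Cl2, rt
Reagents that add atoms: none
Why: Hydrolysis of the silyl enol ether should protonate C7 from the open face syn to the bridge (kinetic endo isopropyl), and base-mediated epimerisation α to the ketone then funnels both epimers to the more stable exo isomer with isopropyl cis to the bridge; C9 cannot enolise (bridgehead), and any retro-oxa-Michael opening recloses to the same ketone.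

**Step 11**
Reactants: 20 bridged dienone
Product: 22 4-hydroxy-6,9-epoxyguai-1(10)-en-8-one (4-OH cis to 5-H), via tertiary hydroperoxide 21 (not isolated)
Conditions: Mn(dpm)3 (10 mol %), PhSiH3, O2 (1 atm), iPrOH/CH2Cl2, 0 °C; then PPh3
Reagents that add atoms: dioxygen, O=O
Why: Mukaiyama hydration, in which hydrogen-atom transfer to the 1,1-disubstituted alkene (faster than to the tetrasubstituted one) gives the tertiary C4 radical that should capture O2 on the face of 5-H, away from C6 and the two-carbon bridge, setting 4-OH cis to 5-H.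

**Step 12**
Reactants: 22 bridged hydroxy ketone
Product: 23 4,6-dihydroxyguai-1(10)-en-8-one
Conditions: SmI2 (2.5 equiv), THF/MeOH, −78 °C; pH 7 buffer
Reagents that add atoms: none
Why: Samarium diiodide cleavage of an α-alkoxy ketone: the ketyl expels the α (and allylic) C9–O bond, α-protonation at C9 should leave C1=C10 in place, and 6-OH is freed with C6 and C7 untouched.

**Step 13**
Reactants: 23 β-hydroxy ketone
Product: 24 4,8-dihydroxyguai-1(10)-en-6-yl acetate
Conditions: SmI2 (30 mol %), CH3CHO (8 equiv), THF, −10 °C
Reagents that add atoms: acetaldehyde, CC=O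
Why: Evans–Tishchenko reduction, in which the samarium-bound hemiacetal of acetaldehyde on O6 delivers hydride intramolecularly to C8 on the face of O6, should give the 6,8-anti relationship and place the acetate on O6 in the same event.

**Step 14**
Reactants: 24 hydroxy acetate; 25 angelic acid
Product: 26 (4S,5R,6R,7R,8S)-6-acetoxy-4-hydroxyguai-1(10)-en-8-yl (Z)-2-methylbut-2-enoate (target)
Conditions: 2,4,6-trichlorobenzoyl chloride, Et3N, toluene, rt; then 24, 80 °C
Reagents that add atoms: none
Why: Yamaguchi esterification through the mixed anhydride should acylate the secondary 8-OH without Z→E isomerisation of the angelate, the tertiary 4-OH being unreactive.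

**Compound list**
1 | cyclopentane-1,3-dione | O=C1CCC(=O)C1 | starting material
2 | 3-iodocyclopent-2-en-1-one | O=C1C=C(I)CC1 | intermediate
3 | ethyl diazoacetate | CCOC(=O)C=[N+]=[N-] | starting material
4 | ethyl 2-diazo-2-(3-oxocyclopent-1-en-1-yl)acetate | CCOC(=O)C(=[N+]=[N-])C1=CC(=O)CC1 | intermediate
5 | 3-methylbutanal | CC(C)CC=O | starting material
6 | morpholine | C1COCCN1 | starting material
7 | (E)-4-(3-methylbut-1-en-1-yl)morpholine | CC(C)/C=C/N1CCOCC1 | intermediate
8 | chloroacetyl chloride | ClCC(=O)Cl | starting material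
9 | (E)-1-chloro-4-methyl-3-(morpholin-4-ylmethylidene)pentan-2-one (geometry immaterial) | ClCC(=O)/C(C(C)C)=C/N1CCOCC1 | intermediate (not isolated)
10 | 2-(chloroacetyl)-3-methylbutanal (racemic, largely enolised) | CC(C)C(C=O)C(=O)CCl | intermediate
11 | 4-isopropylfuran-3(2H)-one | CC(C)C1=COCC1=O | intermediate (not isolated)
12 | tert-butyl[(4-isopropylfuran-3-yl)oxy]dimethylsilane | CC(C)c1cocc1O[Si](C)(C)C(C)(C)C | intermediate
13 | ethyl 5-(tert-butyldimethylsilyloxy)-4-isopropyl-6-(3-oxocyclopent-1-en-1-yl)-2-oxabicyclo[3.1.0]hex-3-ene-6-carboxylate, cyclopentenyl endo | CCOC(=O)[C@]1(C2=CC(=O)CC2)[C@H]3OC=C(C(C)C)[C@]31O[Si](C)(C)C(C)(C)C | intermediate (not isolated)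
14 | ethyl (5R,6S,9R)-8-(tert-butyldimethylsilyloxy)-6,9-epoxy-4-oxo-15-norguaia-1(10),7-dien-14-oate; 5-H and the oxygen bridge on the same face | CC(C)C1=C(O[Si](C)(C)C(C)(C)C)[C@H]2C(C(=O)OCC)=C3CCC(=O)[C@H]3[C@@H]1O2 | intermediate
15 | ethyl 8-(tert-butyldimethylsilyloxy)-6,9-epoxyguaia-1(10),4(15),7-trien-14-oate; C5, C6, C9 as in 14 | CC(C)C1=C(O[Si](C)(C)C(C)(C)C)[C@H]2C(C(=O)OCC)=C3CCC(=C)[C@H]3[C@@H]1O2 | intermediate
16 | 8-(tert-butyldimethylsilyloxy)-6,9-epoxyguaia-1(10),4(15),7-trien-14-ol; C5, C6, C9 as in 14 | CC(C)C1=C(O[Si](C)(C)C(C)(C)C)[C@H]2C(CO)=C3CCC(=C)[C@H]3[C@@H]1O2 | intermediate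
17 | 14-methanesulfonate of 16 | CC(C)C1=C(O[Si](C)(C)C(C)(C)C)[C@H]2C(COS(C)(=O)=O)=C3CCC(=C)[C@H]3[C@@H]1O2 | intermediate (not isolated)
18 | 8-(tert-butyldimethylsilyloxy)-6,9-epoxyguaia-1(10),4(15),7-triene; C5, C6, C9 as in 14 | CC(C)C1=C(O[Si](C)(C)C(C)(C)C)[C@H]2C(C)=C3CCC(=C)[C@H]3[C@@H]1O2 | intermediate
19 | 6,9-epoxyguaia-1(10),4(15)-dien-8-one, C7 epimer (isopropyl trans to the oxygen bridge) | O=C1[C@H]2C(C)=C3CCC(=C)[C@H]3[C@H](O2)[C@H]1C(C)C | intermediate (not isolated)
20 | 6,9-epoxyguaia-1(10),4(15)-dien-8-one; 5-H, oxygen bridge and isopropyl on the same face | O=C1[C@H]2C(C)=C3CCC(=C)[C@H]3[C@H](O2)[C@@H]1C(C)C | intermediate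
21 | 4-hydroperoxy-6,9-epoxyguai-1(10)-en-8-one; 4-OOH cis to 5-H | O=C1[C@H]2C(C)=C3CC[C@](C)(OO)[C@H]3[C@H](O2)[C@@H]1C(C)C | intermediate (not isolated)
22 | 4-hydroxy-6,9-epoxyguai-1(10)-en-8-one; 4-OH, 5-H, oxygen bridge and isopropyl on the same face | O=C1[C@H]2C(C)=C3CC[C@](C)(O)[C@H]3[C@H](O2)[C@@H]1C(C)C | intermediate
23 | 4,6-dihydroxyguai-1(10)-en-8-one; 4-OH, 5-H, 6-OH and 7-isopropyl on the same face | O=C1CC(C)=C2CC[C@](C)(O)[C@H]2[C@H](O)[C@@H]1C(C)C | intermediate
24 | 4,8-dihydroxyguai-1(10)-en-6-yl acetate; 8-OH on the face opposite to 6-OAc | O[C@H]1CC(C)=C2CC[C@](C)(O)[C@H]2[C@H](OC(C)=O)[C@@H]1C(C)C | intermediate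
25 | angelic acid, (Z)-2-methylbut-2-enoic acid | C/C=C(/C)C(=O)O | starting material
26 | (4S,5R,6R,7R,8S)-6-acetoxy-4-hydroxyguai-1(10)-en-8-yl (Z)-2-methylbut-2-enoate | C/C=C(/C)C(=O)O[C@H]1CC(C)=C2CC[C@](C)(O)[C@H]2[C@H](OC(C)=O)[C@@H]1C(C)C | target

**Total step count:** 14 steps.
**Longest linear sequence:** 12 steps (5 → 7 → 10 → 12 → 14 → 15 → 16 → 18 → 20 → 22 → 23 → 24 → 26).

**Steps most likely to fail**

Step 6. The carbenoid may be captured at C2 of the very electron-rich furan without clean ring closure (proton loss or silyl transfer from the zwitterion-like adduct), and enantiofacial selection by the catalyst alone may be insufficient. The fallback replaces catalyst control by auxiliary control; it sets out from 2 and 12 and returns at 16. Methyl (S)-lactate is acylated with bromoacetyl bromide to methyl (S)-2-(bromoacetoxy)propanoate F1, which N,N′-ditosylhydrazine and DBU convert into methyl (S)-2-(diazoacetoxy)propanoate F2. Coupling of F2 with 2 under the conditions of step 2 gives the lactate vinyldiazoacetate F3. Its decomposition with achiral Rh2(O2CC7H15)4 in the presence of 12 gives the lactate ester of the (4+3) adduct F4, the auxiliary carbonyl shielding one face of the carbenoid. Methylenation as in step 7 gives the exocyclic methylene lactate ester F5, and iBu2AlH then cleaves the auxiliary and delivers 16.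

Step 13. The transannular hydride transfer in the seven-membered ring may be slow, so that aldol or Tishchenko consumption of acetaldehyde and epimerisation at C7 compete. The fallback sets out from 23 and returns at 26. Saksena–Evans reduction of 23 with Me4NBH(OAc)3 in MeCN/AcOH gives, by intramolecular hydride delivery from the O6-bound borohydride, the anti triol guai-1(10)-ene-4,6,8-triol F6. Yamaguchi acylation with one equivalent of the mixed anhydride of 25 takes the less hindered 8-OH to the 8-angelate F7, and acetylation of the remaining 6-OH (Ac2O, DMAP, pyridine) gives 26.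

Step 11. Hydrogen-atom transfer to the tetrasubstituted C1=C10 alkene or reduction of the ketone may accompany the wanted hydration, and facial selectivity in oxygen capture may be incomplete. The fallback uses ionic instead of radical hydration; it sets out from 20 and returns at 22. Oxymercuration of 20 with Hg(OAc)2 in THF/H2O attacks only the unhindered 1,1-disubstituted alkene and delivers water to C4 on the face of 5-H, giving the organomercurial F8. Radical demercuration with Bu3SnH (AIBN) replaces mercury by hydrogen without touching the ketone and gives 22.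

**Further compounds**
F1 | step 6 | methyl (S)-2-(bromoacetoxy)propanoate | C[C@H](OC(=O)CBr)C(=O)OC
F2 | step 6 | methyl (S)-2-(diazoacetoxy)propanoate | C[C@H](OC(=O)C=[N+]=[N-])C(=O)OC
F3 | step 6 | (S)-1-methoxy-1-oxopropan-2-yl 2-diazo-2-(3-oxocyclopent-1-en-1-yl)acetate | C[C@H](OC(=O)C(=[N+]=[N-])C1=CC(=O)CC1)C(=O)OC
F4 | step 6 | (S)-1-methoxy-1-oxopropan-2-yl ester analogue of 14 | CC(C)C1=C(O[Si](C)(C)C(C)(C)C)[C@H]2C(C(=O)O[C@@H](C)C(=O)OC)=C3CCC(=O)[C@H]3[C@@H]1O2
F5 | step 6 | (S)-1-methoxy-1-oxopropan-2-yl ester analogue of 15 | CC(C)C1=C(O[Si](C)(C)C(C)(C)C)[C@H]2C(C(=O)O[C@@H](C)C(=O)OC)=C3CCC(=C)[C@H]3[C@@H]1O2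
F6 | step 13 | guai-1(10)-ene-4,6,8-triol, configuration as in 26 | O[C@H]1CC(C)=C2CC[C@](C)(O)[C@H]2[C@H](O)[C@@H]1C(C)C
F7 | step 13 | 4,6-dihydroxyguai-1(10)-en-8-yl (Z)-2-methylbut-2-enoate | C/C=C(/C)C(=O)O[C@H]1CC(C)=C2CC[C@](C)(O)[C@H]2[C@H](O)[C@@H]1C(C)C
F8 | step 11 | 15-(acetoxymercurio)-4-hydroxy-6,9-epoxyguai-1(10)-en-8-one | O=C1[C@H]2C(C)=C3CC[C@](C[Hg]OC(C)=O)(O)[C@H]3[C@H](O2)[C@@H]1C(C)C
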